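- At early times the two earlier runs already stand near their plateaus: at their first points, 8.00 min and 2.50 min, dawn reads 85.9% links and noon 47.5%. We therefore start from an equilibrium.

| flask | first end groups | second end groups | protic impurity | remark | time |
|---|---|---|---|---|---|
| dawn | 0.20 M | 0.50 M | 10 mM | run made earlier |  |
| noon | 0.79 M | 0.50 M | 10 mM | run made earlier |  |
| larch | 0.50 M | 0.500 M | 10.0 mM |  | 1.0 h |
| oak | 0.15 M | 0.500 M | 10.0 mM |  | 1.0 h |

- dawn (time / min: links / %): 8.00: 85.9; 15.0: 84.8; 25.0: 82.3; 30.0: 83.0
- noon (time / min: links / %): 2.50: 47.5; 6.00: 45.6; 12.0: 46.4; 30.0: 46.6

(readings scatter by 1 percentage point)

- which of the two ends with the longer chains by the average number of monomer units in a chain (unreacted monomers counted as chains of one) ("neither" if they lie within 10%) (larch / oak / neither)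
- average number of monomer units in a chain (unreacted monomers counted as chains of one) at the end, larch
- average number of monomer units in a chain (unreacted monomers counted as chains of one) at the end, oak

- each molecule carries two end groups: a chain counts once for every two ends that are left, dead ends included; the units are half of the end groups of the two monomers charged

- Each link removes two ends, so chain length is ([first]₀ + [second]₀)/([first]₀ + [second]₀ − 2[links]).
- Mean readings give [links] = 0.168 M in dawn and 0.368 M in noon. Letting the impurity cap second ends leaves free [second] = 0.322 M and 0.122 M, with [first] = 0.0320 M and 0.422 M.
- The plain quotient [links]/([first][second]) gives 16.3 /M and 7.15 /M, which disagree. If each link also frees one unseen by-product, [links]²/([first][second]) gives 2.74 and 2.61. Their mean is our end quotient, an equilibrium constant read from the plateaus, 2.68.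
- Solving that quotient gives larch [links] = 0.307 M, length 2.59. Oak gets 0.132 M, length 1.68.
- The weak link is assuming the plateau lasts 1.0 h. Dawn's later pair of readings lies 2.7 percentage points below its earlier pair, though noon shows 0.05 points, so this is a weak reading.
- Read through the quotient as a first-order loss of free second ends, dawn's fall gives 0.0157 /min.
- For larch we let links give back part of each loss, so in our reckoning free [second] decays pseudo-first-order, with that constant times 0.681. This integrates to 0.0962 M at the end, and the quotient then gives [links] = 0.252 M, length 2.02.
- We commit to larch between 2.02 and 2.59, still above oak's 1.68.
- The forecast says larch, 2.58 and 1.68, beside our no-loss figures, on the ground that “these look like equilibria rather than slow kinetics”.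
- The flask gives larch, with 2.28 for larch and 1.62 for oak.

    first end groups + second end groups ⇌ links + by-product (K = 3.10, k = 7.10 /M/min)
    second end groups + protic impurity → quenched reagent (k = 6.20 /M/min)
    second end groups → decomposed reagent (k = 0.0110 /min)

- Larch stood at 2.58 after 0.250 h, then slid to 2.28 as free second ends fell to 23.0% of charge. That amount in the end quotient gives 53.5% links against larch's 56.1%. In a neighbour of larch charged with 1.2 M of first end groups, with 11.9% of its second end groups left, it gives 30.4% against that flask's 32.3%. The way back is the largest single effect on larch's length: without it larch ends at 33.4 against 2.28.

The readings come from a simulation with constants of no real substance; noise was put on by code.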